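## Structural features

The target is a 3→8' linked biflavanoid. The upper unit is an eriodictyol-type flavanone (rings A and C, catechol ring B on C2). Its C3 is bonded directly to C8' of a lower taxifolin-type dihydroflavonol (rings D and F, catechol ring E on C2', hydroxyl on C3'). The four stereocentres form two adjacent trans pairs, C2/C3 (2S,3R) and C2'/C3' (2R,3R). The pairs are separated by the C3–C8' bond, so the configuration of one half cannot be relayed to the other. All four centres are labile: C3 and C3' are alpha to ketones, and C2 and C2' are lost if ring C or ring F opens by retro-oxa-Michael reaction under base. The eight phenols (two catechols) and the 3'-alcohol are best unveiled only in the last step. The real difficulty is ring D, a pentasubstituted benzene that carries O1', the C4' acyl carbon, oxygens at C5' and C7', and at C8' a bond to the hindered, stereogenic C3. Electrophilic substitution cannot reliably tell C8' from C6'. The key step uses the C4a'=C8a' bond of a preformed ring F: C8a' is the electrophilic beta carbon of a vinylogous ester and C4a' can carry a leaving group, so a 1,1-dimethoxy-3-silyloxybutadiene with an acetate arm on its nucleophilic terminus can add across this bond and aromatise, which fixes 5'-OMe, 7'-OH and the C8' carbon substituent in one operation.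

## Logic of the disconnections

**23 ⇒ 22.** Nine O–C bonds are cut: eight O–benzyl bonds and the O5'–methyl bond. The polyphenol is oxidation- and base-sensitive, so every oxygen stays masked until the end. The demand on the forward step is one non-basic reagent that removes both ether types without opening ring C or ring F.

**22 ⇒ 20 + 1.** O1–C2 and C2–C3 of ring C are cut. This is the retron of a condensation between an ortho-hydroxyaryl benzyl ketone and an aryl aldehyde, followed by oxa-Michael closure. It removes ring C, ring B and two stereocentres at once and makes the route convergent. The forward step must set C2 by catalyst control, because the lower stereocentres are too remote to help; C3 then settles trans by enolisation.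

**20 ⇒ 19 ⇒ 16 + 17.** The C4–C4a acyl–arene bond is cut, after one ortho O–benzyl bond has been re-formed on paper. The arene 17 is threefold symmetric and very nucleophilic, so ring A comes from one commercial piece with no regiochemical question. The forward steps must acylate without a strong metal Lewis acid and then free exactly one ortho oxygen.

**16 ⇒ 15 ⇒ 14.** Only functional groups change: the acid goes back to its methyl ester and the O7'–benzyl bond is cut. The free 7'-phenol next to the arm would lactonise once the acid is activated, so it is capped first. The ester must be cleaved without hydroxide, because enolisation at C3' lets O1' leave and would erode C2' and C3'.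

**14 ⇒ 7 + 11.** This is the key disconnection. C4a'–C5' and C8'–C8a' are cut, which removes the whole of ring D. The gain is large: the 5'-OMe/7'-OH/8'-carbon pattern is written by the polarity of the two partners, and both partners are small. The forward step must give complete regiocontrol and a clean aromatisation by loss of HBr and methanol that leaves ring F and its two stereocentres untouched.

**7 ⇒ 6 ⇒ 5 ⇒ 4.** The C4a'–Br bond, the O3'–benzyl bond and the C3'–O bond are cut in turn. An oxygenated diene could in principle deliver O3' during ring-F formation, but only if the oxygen sits on the diene terminus that bonds to the aldehyde carbon (C4 of the diene). An oxygen on C2 of the diene would end up on C4a', the alpha carbon of the enone. Such 4-alkoxy dienes offer no dependable enantio- or cis/trans control, and repairing a cis product by base equilibration at C3' risks opening ring F. The plan therefore forms ring F with the unsubstituted diene and adds O3' afterwards by enolate oxidation anti to the C2' aryl group, so trans is set kinetically.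

**4 ⇒ 1 + 2.** C2'–C3' and O1'–C8a' are cut, the retron of a catalytic asymmetric hetero-Diels–Alder reaction. Both pieces are commercial, and the step sets C2', from which C3' is later derived. The demand is high enantioselectivity with an electron-rich aryl aldehyde.

**11 ⇒ 10 ⇒ 8 + 9.** The O–Si bond is cut, then the C–C bond between the arm methylene and the future C8'. This reduces the diene to a commercial vinylogous ester and a bromoacetate. The forward steps must alkylate at the alpha' methyl group and then enolise the ketone rather than the ester.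

## Other disconnections considered

**Alternative 1:** The cut runs through ring C at C2–C3 and O1–C8a, before ring A exists.

- Forward key step: diene A1, a 1-methoxy-3-silyloxybutadiene whose terminal carbon already carries ring D of a perbenzylated flavan-3-ol lower unit, reacts with aldehyde 1 under Ti(OiPr)4–BINOL (tetravalent titanium). Acid then expels methanol to give dihydropyranone A2.
- In its favour: C2 is set by a catalytic reaction type with a long record for aryl aldehydes, and C3 can settle trans afterwards.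
- Against it here: the attacking diene terminus is bonded to a doubly ortho-substituted aryl ring, a far more hindered nucleophile than this reaction type normally sees. A1 itself needs a carbon substituent at C8' of a flavan, which brings back the C6'/C8' ambiguity. In A2 the lower unit has a methylene at C4', so a late benzylic oxidation is needed in the presence of other benzylic ether positions. Ring A is still missing and would need a benzannulation of the same kind as steps 4 and 7.
- Comparison: on control of C2 this alternative is the better of the two, since step 12 of the chosen plan is a proposed method. On arene construction it is at best equal, because it still needs one benzannulation and solves ring D by classical substitution. On step economy it is worse (ring A annulation plus C4' oxidation).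

**Alternative 2:** The cut is O1'–C2' of ring F.

- Forward key step: Ag2O (monovalent silver) oxidises the free catechol of the alpha-benzyloxy dihydrochalcone A3 to its ortho-quinone. Tautomerisation gives a para-quinone methide electrophilic at C2', and the ring-D phenol adds to close ring F, giving A4.
- In its favour: C3' comes from the chiral pool acid A5, so the lower half needs no asymmetric catalyst. C2' follows by 1,2-induction and, since the addition is reversible, should settle trans. The conditions are mild and biomimetic.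
- Against it here: ring D must be made by classical chemistry with an allyl group steered to C8' and three oxygens differentiated. The acylation that joins ring D to the A5-derived acid puts C3' alpha to a new ketone under Lewis-acid conditions. The catechol must be free while every other phenol is protected, so A4 needs re-protection. The allyl group needs two further oxidation steps to become the acetate arm. Addition of nucleophiles to the ortho-quinone competes with the tautomerisation.
- Comparison: on stereochemical economy of the lower half it is better than the chosen plan, which spends steps 1–3 on C2' and C3'. Its key step is of comparable novelty, so the risk is about equal. Structurally it forms one C–O bond and one stereocentre and leaves the hard part, ring D, to substitution chemistry. The step count is similar or slightly higher.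

**Alternative 3:** The cut is C3–C8', formed by migration.

- Forward key step: the 2'-hydroxychalcone A6, with ring D on its beta carbon, is oxidised by Tl(NO3)3 (trivalent thallium) in methanol. Ring D shifts from C2 to C3 with loss of monovalent thallium, and acid closes ring C through O1–C2 to give chromone A7.
- In its favour: the oxidative 1,2-aryl shift is established chemistry for 3-arylchromones, the migrating ring is electron-rich, and the skeleton is assembled by a simple aldol condensation.
- Against it here: the reagent is a stoichiometric toxic metal oxidant that can also attack electron-rich rings and benzyl ethers. The migrating group is doubly ortho-substituted. Making A6 needs strong base on a lower unit whose ring F opens under base, and needs an 8'-formyl lower unit, so the C6'/C8' problem returns. A7 has no ring B and neither upper stereocentre, so a conjugate arylation at C2 of a hindered, deactivated 3-arylchromone with control of absolute configuration would have to follow, for which no dependable method exists.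
- Comparison: its key step is known chemistry, which is better than the chosen plan's key step. The step count to A7 is roughly equal. On stereochemistry it is clearly worse, because C2 and C3 must be created last on a flat chromone, and on arene regiocontrol it is also worse.

Key step: step 7

Assumption: (S)-BINOL in step 1 is taken to direct attack to the Si face of the aryl aldehyde and so give the (S)-pyranone; if this sense proves opposite, the mirror-image ligand is used. Step 12 is written for the catalyst enantiomer that gives the (2S) closure.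

## Route

Step 1
Reactants: 1 3,4-bis(benzyloxy)benzaldehyde; 2 (E)-1-methoxy-3-(trimethylsilyloxy)buta-1,3-diene
Product: 4 (S)-2-[3,4-bis(benzyloxy)phenyl]-2,3-dihydro-4H-pyran-4-one, via aldol adduct 3 (not isolated)
Conditions: Ti(OiPr)4 (10 mol %), (S)-BINOL (20 mol %), 4 Å MS, Et2O, −20 °C; then CF3CO2H, CH2Cl2, 0 °C
Reagents that add atoms: none
Why: Catalytic asymmetric hetero-Diels–Alder reaction of an aryl aldehyde with a 1-methoxy-3-silyloxybutadiene, which under the Ti(OiPr)4–BINOL catalyst (tetravalent titanium) runs as a Mukaiyama aldol addition to 3 followed by acid-induced cyclisation with loss of methanol; the ligand fixes the future C2' (S in 4, the same spatial arrangement as 2'R once C3' carries oxygen).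

Step 2
Reactants: 4 (S)-2-[3,4-bis(benzyloxy)phenyl]-2,3-dihydro-4H-pyran-4-one
Product: 5 (2R,3R)-2-[3,4-bis(benzyloxy)phenyl]-3-hydroxy-2,3-dihydro-4H-pyran-4-one
Conditions: NaN(SiMe3)2, THF, −78 °C; then 2-(phenylsulfonyl)-3-phenyloxaziridine, −78 °C; AcOH quench
Reagents that add atoms: 2-(phenylsulfonyl)-3-phenyloxaziridine, O=S(=O)(c1ccccc1)N1OC1c1ccccc1
Why: Enolate hydroxylation with an N-sulfonyloxaziridine; the only enolisable position is C3', and the oxidant should approach the enolate face opposite the adjacent pseudo-equatorial aryl group, which sets C3' trans (3'R) kinetically, with no equilibration needed.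

Step 3
Reactants: 5 (2R,3R)-2-[3,4-bis(benzyloxy)phenyl]-3-hydroxy-2,3-dihydro-4H-pyran-4-one
Product: 6 (2R,3R)-3-(benzyloxy)-2-[3,4-bis(benzyloxy)phenyl]-2,3-dihydro-4H-pyran-4-one
Conditions: BnOC(=NH)CCl3, TfOH (5 mol %), CH2Cl2–cyclohexane, 0 °C → rt
Reagents that add atoms: benzyl 2,2,2-trichloroacetimidate, N=C(OCc1ccccc1)C(Cl)(Cl)Cl
Why: Acid-catalysed O-benzylation with a trichloroacetimidate; no base is present, so the alpha-hydroxy ketone should neither epimerise nor open by retro-oxa-Michael reaction.

Step 4
Reactants: 6 (2R,3R)-3-(benzyloxy)-2-[3,4-bis(benzyloxy)phenyl]-2,3-dihydro-4H-pyran-4-one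
Product: 7 (2R,3R)-3-(benzyloxy)-2-[3,4-bis(benzyloxy)phenyl]-5-bromo-2,3-dihydro-4H-pyran-4-one
Conditions: NBS, CH2Cl2, 0 °C, dark
Reagents that add atoms: N-bromosuccinimide, O=C1CCC(=O)N1Br
Why: Electrophilic alpha-bromination of a vinylogous ester (attack of the enol-ether carbon C4a' on bromine, then loss of the proton from the oxocarbenium ion), a standard reaction of beta-alkoxy enones; under these non-acidic conditions the enol-ether carbon should react well before the dialkoxyphenyl ring.

Step 5
Reactants: 8 4,4-dimethoxybut-3-en-2-one; 9 methyl bromoacetate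
Product: 10 methyl 6,6-dimethoxy-4-oxohex-5-enoate
Conditions: LiN(iPr)2, THF, −78 °C; then 9, −78 → −30 °C
Reagents that add atoms: none
Why: Alpha'-alkylation of the kinetic cross-conjugated lithium enolate of a vinylogous ester (Stork–Danheiser-type regiochemistry) with a reactive alpha-bromo ester; this attaches the arm methylene to the future C8'.

Step 6
Reactants: 10 methyl 6,6-dimethoxy-4-oxohex-5-enoate
Product: 11 methyl (3Z)-6,6-dimethoxy-4-(trimethylsilyloxy)hexa-3,5-dienoate
Conditions: Me3SiOTf, Et3N, Et2O, 0 °C; used crude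
Reagents that add atoms: trimethylsilyl trifluoromethanesulfonate, C[Si](C)(C)OS(=O)(=O)C(F)(F)F
Why: Soft enolisation with a silyl triflate and a tertiary amine; the strongly Lewis-basic vinylogous carbonate carbonyl is silylated and then deprotonated at the adjacent methylene in preference to the ester, which should give the (Z)-silyl dienol ether.

Step 7
Reactants: 7 (2R,3R)-3-(benzyloxy)-2-[3,4-bis(benzyloxy)phenyl]-5-bromo-2,3-dihydro-4H-pyran-4-one; 11 methyl (3Z)-6,6-dimethoxy-4-(trimethylsilyloxy)hexa-3,5-dienoate
Product: 14 methyl 2-[(2R,3R)-3-(benzyloxy)-2-[3,4-bis(benzyloxy)phenyl]-7-hydroxy-5-methoxy-4-oxochroman-8-yl]acetate, via bromo ketal cycloadduct 12 (not isolated), via bromo methoxy enone 13 (not isolated)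
Conditions: 11 (2 equiv), Me3SiOTf (0.2 equiv), CH2Cl2, −78 → 0 °C; then DBU (3 equiv), 0 °C → rt; aq. NH4Cl
Reagents that add atoms: none
Why: Proposed new method: Me3SiOTf silylates the carbonyl of 7 to an oxocarbenium ion whose C8a' is attacked by the nucleophilic terminus of 11 (the carbon bearing the CH2CO2Me arm, which receives the push of the silyloxy group and, vinylogously, of the ketene acetal), a vinylogous Mukaiyama–Michael addition of the kind established for 2,3-dihydropyran-4-ones. The bromo silyl enol ether so formed closes ring D by 6-exo-trig attack of C4a' on the dimethoxycarbenium carbon of the side chain, so the net outcome is that of a polarity-matched Diels–Alder addition and gives 12; a concerted [4+2] path would lead to the same compound. Ionisation of the ketal with loss of Me3SiOMe gives the vinylogous ester 13, DBU then removes HBr across C8a'–C4a', an elimination driven by aromatisation, and the resulting dienone tautomerises to the 7'-phenol. The closest known reaction types are the Diels–Alder and aromatisation sequences of 1,1-dialkoxy-3-silyloxybutadienes with halo-quinones and with 3-acyl- or 3-cyanochromones. The selectivity needed is regiochemical, and the substrate secures it: the donor pattern of the diene and the acceptor pattern of the bromo enone allow only C8'–C8a' and C5'–C4a' bonding, so the arm ends next to O1', C5' keeps one methyl ether and C7' becomes the free phenol, while bromine marks C4a' and serves as the leaving group. No new stereocentre survives, since C4a', C8' and C8a' of 12 and 13 all become sp2; C2' is a spectator and C3' is already in its more stable trans arrangement.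

Step 8
Reactants: 14 methyl 2-[(2R,3R)-3-(benzyloxy)-2-[3,4-bis(benzyloxy)phenyl]-7-hydroxy-5-methoxy-4-oxochroman-8-yl]acetate
Product: 15 methyl 2-[(2R,3R)-3,7-bis(benzyloxy)-2-[3,4-bis(benzyloxy)phenyl]-5-methoxy-4-oxochroman-8-yl]acetate
Conditions: BnBr, K2CO3, DMF, rt
Reagents that add atoms: benzyl bromide, BrCc1ccccc1
Why: Williamson etherification of the acidic 7'-phenol (para to the C4' carbonyl), for which the weak base K2CO3 suffices; capping it prevents lactonisation onto the arm once the acid is activated in step 10.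

Step 9
Reactants: 15 methyl 2-[(2R,3R)-3,7-bis(benzyloxy)-2-[3,4-bis(benzyloxy)phenyl]-5-methoxy-4-oxochroman-8-yl]acetate
Product: 16 2-[(2R,3R)-3,7-bis(benzyloxy)-2-[3,4-bis(benzyloxy)phenyl]-5-methoxy-4-oxochroman-8-yl]acetic acid
Conditions: Me3SnOH, ClCH2CH2Cl, 70 °C; 5% aq. HCl work-up
Reagents that add atoms: trimethyltin hydroxide, C[Sn](C)(C)O
Why: Neutral methyl ester cleavage with Me3SnOH, chosen over aqueous hydroxide because hydroxide could enolise C3' and let the O1' phenoxide leave, which would erode C2' and C3'.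

Step 10
Reactants: 16 2-[(2R,3R)-3,7-bis(benzyloxy)-2-[3,4-bis(benzyloxy)phenyl]-5-methoxy-4-oxochroman-8-yl]acetic acid; 17 1,3,5-tris(benzyloxy)benzene
Product: 19 (2R,3R)-3,7-bis(benzyloxy)-2-[3,4-bis(benzyloxy)phenyl]-5-methoxy-8-{2-oxo-2-[2,4,6-tris(benzyloxy)phenyl]ethyl}chroman-4-one, via mixed trifluoroacetic anhydride 18 (not isolated)
Conditions: (CF3CO)2O, CH2Cl2, 0 °C; then 17 (1.5 equiv), 0 °C → rt
Reagents that add atoms: none
Why: Friedel–Crafts acylation through the mixed trifluoroacetic anhydride, which needs no metal Lewis acid with an arene as electron-rich as 17 and so should leave the benzyl ethers and ring F untouched; the threefold symmetry of 17 removes any regiochemical question.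

Step 11
Reactants: 19 (2R,3R)-3,7-bis(benzyloxy)-2-[3,4-bis(benzyloxy)phenyl]-5-methoxy-8-{2-oxo-2-[2,4,6-tris(benzyloxy)phenyl]ethyl}chroman-4-one
Product: 20 (2R,3R)-3,7-bis(benzyloxy)-8-{2-[2,4-bis(benzyloxy)-6-hydroxyphenyl]-2-oxoethyl}-2-[3,4-bis(benzyloxy)phenyl]-5-methoxychroman-4-one
Conditions: MgBr2·OEt2 (3 equiv), PhMe–Et2O, 70 °C; 1 M HCl work-up
Reagents that add atoms: none
Why: Chelation-controlled debenzylation: MgBr2 bridges the new ketone and one ortho ether oxygen and bromide removes that benzyl group; the magnesium phenoxide then formed protects the second ortho ether, and the methyl ether and the non-chelated benzyl ethers should not react.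

Step 12
Reactants: 20 (2R,3R)-3,7-bis(benzyloxy)-8-{2-[2,4-bis(benzyloxy)-6-hydroxyphenyl]-2-oxoethyl}-2-[3,4-bis(benzyloxy)phenyl]-5-methoxychroman-4-one; 1 3,4-bis(benzyloxy)benzaldehyde
Product: 22 (2S,3R)-5,7-bis(benzyloxy)-2-[3,4-bis(benzyloxy)phenyl]-3-[(2R,3R)-3,7-bis(benzyloxy)-2-[3,4-bis(benzyloxy)phenyl]-5-methoxy-4-oxochroman-8-yl]chroman-4-one, via alpha-aryl chalcone 21 (not isolated)
Conditions: 1 (1.5 equiv), 1-(trans-2-aminocyclohexyl)-3-[3,5-bis(trifluoromethyl)phenyl]thiourea (20 mol %, enantiomer chosen for the 2S configuration of 22), PhCO2H (20 mol %), 4 Å MS, PhMe, 40 °C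
Reagents that add atoms: none
Why: Proposed new method: the primary amine condenses with 1 to an aldimine, Mannich-type addition of the enol of 20 and loss of the amine give chalcone 21 (Knoevenagel condensation), and the thiourea then binds the enone carbonyl while the amine acts as general base for 6-endo-trig oxa-Michael addition of the phenol, so the catalyst selects the face at C2 (2S); C3 is set by protonation of the enol and equilibrates to trans (3R) because its hydrogen is both alpha to the ketone and benzylic; the closest known reaction types are the amine-mediated condensation of 2'-hydroxydeoxybenzoins with aryl aldehydes to trans-2,3-diarylchroman-4-ones and the thiourea-catalysed enantioselective oxa-Michael closure of activated 2'-hydroxychalcones.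

Step 13
Reactants: 22 (2S,3R)-5,7-bis(benzyloxy)-2-[3,4-bis(benzyloxy)phenyl]-3-[(2R,3R)-3,7-bis(benzyloxy)-2-[3,4-bis(benzyloxy)phenyl]-5-methoxy-4-oxochroman-8-yl]chroman-4-one
Product: 23 (2S,3R)-2-(3,4-dihydroxyphenyl)-3-[(2R,3R)-2-(3,4-dihydroxyphenyl)-3,5,7-trihydroxy-4-oxochroman-8-yl]-5,7-dihydroxychroman-4-one
Conditions: BCl3 (excess), C6HMe5, CH2Cl2, −78 → 0 °C; MeOH, then aqueous work-up
Reagents that add atoms: none
Why: Lewis-acid ether cleavage: BCl3 with pentamethylbenzene as a non-basic benzyl-cation trap should remove all eight benzyl groups at low temperature, and on warming the chelate between the C4' carbonyl and O5' allows cleavage of the peri methyl ether; no base is involved, so the four stereocentres are not exposed to retro-oxa-Michael opening.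

## Compound list

1 | 3,4-bis(benzyloxy)benzaldehyde | O=Cc1ccc(OCc2ccccc2)c(OCc2ccccc2)c1 | starting material
2 | (E)-1-methoxy-3-(trimethylsilyloxy)buta-1,3-diene | CO/C=C/C(=C)O[Si](C)(C)C | starting material
3 | (1E,5S)-5-[3,4-bis(benzyloxy)phenyl]-5-hydroxy-1-methoxypent-1-en-3-one (aldol adduct, free or O-silylated) | CO/C=C/C(=O)C[C@H](O)c1ccc(OCc2ccccc2)c(OCc2ccccc2)c1 | intermediate (not isolated)
4 | (S)-2-[3,4-bis(benzyloxy)phenyl]-2,3-dihydro-4H-pyran-4-one | C1=CO[C@H](c2ccc(OCc3ccccc3)c(OCc3ccccc3)c2)CC1=O | intermediate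
5 | (2R,3R)-2-[3,4-bis(benzyloxy)phenyl]-3-hydroxy-2,3-dihydro-4H-pyran-4-one | C1=CO[C@H](c2ccc(OCc3ccccc3)c(OCc3ccccc3)c2)[C@@H](O)C1=O | intermediate
6 | (2R,3R)-3-(benzyloxy)-2-[3,4-bis(benzyloxy)phenyl]-2,3-dihydro-4H-pyran-4-one | C1=CO[C@H](c2ccc(OCc3ccccc3)c(OCc3ccccc3)c2)[C@@H](OCc2ccccc2)C1=O | intermediate
7 | (2R,3R)-3-(benzyloxy)-2-[3,4-bis(benzyloxy)phenyl]-5-bromo-2,3-dihydro-4H-pyran-4-one | BrC1=CO[C@H](c2ccc(OCc3ccccc3)c(OCc3ccccc3)c2)[C@@H](OCc3ccccc3)C1=O | intermediate (key-step precursor)
8 | 4,4-dimethoxybut-3-en-2-one | COC(OC)=CC(C)=O | starting material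
9 | methyl bromoacetate | COC(=O)CBr | starting material
10 | methyl 6,6-dimethoxy-4-oxohex-5-enoate | COC(=O)CCC(=O)C=C(OC)OC | intermediate
11 | methyl (3Z)-6,6-dimethoxy-4-(trimethylsilyloxy)hexa-3,5-dienoate | COC(OC)=C/C(O[Si](C)(C)C)=C/CC(=O)OC | intermediate (key-step precursor)
12 | methyl 2-[(2R,3R)-3-(benzyloxy)-2-[3,4-bis(benzyloxy)phenyl]-4a-bromo-5,5-dimethoxy-4-oxo-7-(trimethylsilyloxy)-3,4,4a,5,8,8a-hexahydro-2H-chromen-8-yl]acetate (configuration at C4a, C8 and C8a immaterial) | COC(=O)CC1C(O[Si](C)(C)C)=CC(OC)(OC)C2(Br)C(=O)[C@H](OCc3ccccc3)[C@@H](c3ccc(OCc4ccccc4)c(OCc4ccccc4)c3)OC12 | intermediate (not isolated)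
13 | methyl 2-[(2R,3R)-3-(benzyloxy)-2-[3,4-bis(benzyloxy)phenyl]-4a-bromo-5-methoxy-4,7-dioxo-3,4,4a,7,8,8a-hexahydro-2H-chromen-8-yl]acetate (configuration at C4a, C8 and C8a immaterial) | COC(=O)CC1C(=O)C=C(OC)C2(Br)C(=O)[C@H](OCc3ccccc3)[C@@H](c3ccc(OCc4ccccc4)c(OCc4ccccc4)c3)OC12 | intermediate (not isolated)
14 | methyl 2-[(2R,3R)-3-(benzyloxy)-2-[3,4-bis(benzyloxy)phenyl]-7-hydroxy-5-methoxy-4-oxochroman-8-yl]acetate | COC(=O)Cc1c(O)cc(OC)c2c1O[C@H](c1ccc(OCc3ccccc3)c(OCc3ccccc3)c1)[C@@H](OCc3ccccc3)C2=O | intermediate (key-step product)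
15 | methyl 2-[(2R,3R)-3,7-bis(benzyloxy)-2-[3,4-bis(benzyloxy)phenyl]-5-methoxy-4-oxochroman-8-yl]acetate | COC(=O)Cc1c(OCc3ccccc3)cc(OC)c2c1O[C@H](c1ccc(OCc3ccccc3)c(OCc3ccccc3)c1)[C@@H](OCc3ccccc3)C2=O | intermediate
16 | 2-[(2R,3R)-3,7-bis(benzyloxy)-2-[3,4-bis(benzyloxy)phenyl]-5-methoxy-4-oxochroman-8-yl]acetic acid | OC(=O)Cc1c(OCc3ccccc3)cc(OC)c2c1O[C@H](c1ccc(OCc3ccccc3)c(OCc3ccccc3)c1)[C@@H](OCc3ccccc3)C2=O | intermediate
17 | 1,3,5-tris(benzyloxy)benzene | c1ccc(COc2cc(OCc3ccccc3)cc(OCc3ccccc3)c2)cc1 | starting material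
18 | 2-[(2R,3R)-3,7-bis(benzyloxy)-2-[3,4-bis(benzyloxy)phenyl]-5-methoxy-4-oxochroman-8-yl]acetic trifluoroacetic anhydride | O=C(Cc1c(OCc3ccccc3)cc(OC)c2c1O[C@H](c1ccc(OCc3ccccc3)c(OCc3ccccc3)c1)[C@@H](OCc3ccccc3)C2=O)OC(=O)C(F)(F)F | intermediate (not isolated)
19 | (2R,3R)-3,7-bis(benzyloxy)-2-[3,4-bis(benzyloxy)phenyl]-5-methoxy-8-{2-oxo-2-[2,4,6-tris(benzyloxy)phenyl]ethyl}chroman-4-one | O=C(Cc1c(OCc3ccccc3)cc(OC)c2c1O[C@H](c1ccc(OCc3ccccc3)c(OCc3ccccc3)c1)[C@@H](OCc3ccccc3)C2=O)c1c(OCc2ccccc2)cc(OCc2ccccc2)cc1OCc1ccccc1 | intermediate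
20 | (2R,3R)-3,7-bis(benzyloxy)-8-{2-[2,4-bis(benzyloxy)-6-hydroxyphenyl]-2-oxoethyl}-2-[3,4-bis(benzyloxy)phenyl]-5-methoxychroman-4-one | O=C(Cc1c(OCc3ccccc3)cc(OC)c2c1O[C@H](c1ccc(OCc3ccccc3)c(OCc3ccccc3)c1)[C@@H](OCc3ccccc3)C2=O)c1c(O)cc(OCc2ccccc2)cc1OCc1ccccc1 | intermediate
21 | (2R,3R)-3,7-bis(benzyloxy)-8-{(E)-1-[2,4-bis(benzyloxy)-6-hydroxybenzoyl]-2-[3,4-bis(benzyloxy)phenyl]ethenyl}-2-[3,4-bis(benzyloxy)phenyl]-5-methoxychroman-4-one | O=C(/C(=C/c1ccc(OCc2ccccc2)c(OCc2ccccc2)c1)c1c(OCc3ccccc3)cc(OC)c2c1O[C@H](c1ccc(OCc3ccccc3)c(OCc3ccccc3)c1)[C@@H](OCc3ccccc3)C2=O)c1c(O)cc(OCc2ccccc2)cc1OCc1ccccc1 | intermediate (not isolated)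
22 | (2S,3R)-5,7-bis(benzyloxy)-2-[3,4-bis(benzyloxy)phenyl]-3-[(2R,3R)-3,7-bis(benzyloxy)-2-[3,4-bis(benzyloxy)phenyl]-5-methoxy-4-oxochroman-8-yl]chroman-4-one | O=C1c2c(OCc3ccccc3)cc(OCc3ccccc3)cc2O[C@H](c2ccc(OCc3ccccc3)c(OCc3ccccc3)c2)[C@H]1c1c(OCc3ccccc3)cc(OC)c2c1O[C@H](c1ccc(OCc3ccccc3)c(OCc3ccccc3)c1)[C@@H](OCc3ccccc3)C2=O | intermediate
23 | (2S,3R)-2-(3,4-dihydroxyphenyl)-3-[(2R,3R)-2-(3,4-dihydroxyphenyl)-3,5,7-trihydroxy-4-oxochroman-8-yl]-5,7-dihydroxychroman-4-one | O=C1c2c(O)cc(O)cc2O[C@H](c2ccc(O)c(O)c2)[C@H]1c1c(O)cc(O)c2c1O[C@H](c1ccc(O)c(O)c1)[C@@H](O)C2=O | target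

## Step count and least certain steps

Total: 13 steps. Longest linear sequence: 11 steps (steps 1–4, then 7–13). The diene branch (steps 5 and 6) joins at step 7.

**Step 7 (key step, proposed new method).** The bromo vinylogous ester may be too weak an acceptor, so the acid-sensitive diene could decompose under the Lewis acid before the first C–C bond forms. The aromatisation may also take the wrong course: under base, ring F can open by beta-elimination of O1', after which loss of positive bromine would compete with loss of HBr.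

Fallback in known chemistry, building ring F on a preformed ring D; it sets out from 1 and returns at 16:
- Commercial 1-(2,4-dihydroxy-6-methoxyphenyl)ethanone is allylated at its unchelated hydroxyl (allyl bromide, K2CO3, acetone) to 1-[4-(allyloxy)-2-hydroxy-6-methoxyphenyl]ethanone F1.
- Claisen rearrangement (PhNEt2, 190 °C) moves the allyl group to the carbon between the two oxygens, giving 1-(3-allyl-2,4-dihydroxy-6-methoxyphenyl)ethanone F2; the other ortho isomer must be removed here.
- Benzylation of the 4-hydroxyl (BnBr, K2CO3) gives 1-[3-allyl-4-(benzyloxy)-2-hydroxy-6-methoxyphenyl]ethanone F3.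
- Methoxymethylation of the chelated hydroxyl (MOMCl, NaH, DMF) gives 1-[3-allyl-4-(benzyloxy)-6-methoxy-2-(methoxymethoxy)phenyl]ethanone F4.
- Claisen–Schmidt condensation with 1 (KOH, EtOH) gives (E)-1-[3-allyl-4-(benzyloxy)-6-methoxy-2-(methoxymethoxy)phenyl]-3-[3,4-bis(benzyloxy)phenyl]prop-2-en-1-one F5.
- Julia–Colonna epoxidation (poly-L-leucine, urea–H2O2, DBU, THF) gives [3-allyl-4-(benzyloxy)-6-methoxy-2-(methoxymethoxy)phenyl]{(2R,3S)-3-[3,4-bis(benzyloxy)phenyl]oxiran-2-yl}methanone F6.
- HCl in MeOH removes the methoxymethyl group, and the freed phenol opens the benzylic epoxide carbon with inversion to give (2R,3R)-8-allyl-7-(benzyloxy)-2-[3,4-bis(benzyloxy)phenyl]-3-hydroxy-5-methoxychroman-4-one F7.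
- Benzylation as in step 3 gives (2R,3R)-8-allyl-3,7-bis(benzyloxy)-2-[3,4-bis(benzyloxy)phenyl]-5-methoxychroman-4-one F8.
- Lemieux–Johnson cleavage (OsO4 cat., NaIO4, 2,6-lutidine, dioxane–water) gives 2-[(2R,3R)-3,7-bis(benzyloxy)-2-[3,4-bis(benzyloxy)phenyl]-5-methoxy-4-oxochroman-8-yl]acetaldehyde F9.
- Pinnick oxidation (NaClO2, NaH2PO4, 2-methylbut-2-ene) gives 16.

This detour costs ten steps and brings back the ortho/ortho ambiguity that the key step was designed to avoid.

**Step 12 (proposed new method).** The methylene of 20 lies between two doubly ortho-substituted aryl groups, so the condensation may be slow. Facial selection at C2 rests on the catalyst alone and may be poor. Reversible ring opening could also wear down whatever selectivity is reached.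

Fallback in known chemistry; it sets out from 20 and returns at 22. 20 and 1 are condensed with pyrrolidine (EtOH–toluene, 60 °C), the established amine-mediated route from 2'-hydroxydeoxybenzoins and aryl aldehydes to trans-2,3-diarylchroman-4-ones. An achiral amine should give both trans arrangements of the upper unit. Because the lower unit is enantiopure these are diastereomers, 22 and (2R,3S)-5,7-bis(benzyloxy)-2-[3,4-bis(benzyloxy)phenyl]-3-[(2R,3R)-3,7-bis(benzyloxy)-2-[3,4-bis(benzyloxy)phenyl]-5-methoxy-4-oxochroman-8-yl]chroman-4-one F10, and are separable by chromatography or crystallisation. F10 is resubmitted to pyrrolidine, which reopens ring C through 21 and redistributes the material towards 22.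

**Step 2.** The enolate of 4 can expel O1' by beta-elimination, which would destroy the C2' configuration. Facial selectivity of the oxidation could also be incomplete.

Fallback; it sets out from 4 and returns at 5. Mn(OAc)3 (trivalent manganese) in benzene at reflux acetoxylates the alpha' position of enones without a free basic enolate, a reaction known for 2-substituted 2,3-dihydropyran-4-ones with the acetate entering trans. It should give (2R,3R)-2-[3,4-bis(benzyloxy)phenyl]-4-oxo-3,4-dihydro-2H-pyran-3-yl acetate F11. Brief methanolysis (K2CO3 cat., MeOH, −10 °C) then gives 5.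

**Step 10.** The activated acyl group may be captured intramolecularly by O7' with loss of its benzyl group (lactonisation), or the arene may be acylated by the trifluoroacetyl end of the anhydride.

Fallback; it sets out from 16 and returns at 20, so step 11 is bypassed. 16 is esterified with commercial 3,5-bis(benzyloxy)phenol (EDC·HCl, DMAP, CH2Cl2) to 3,5-bis(benzyloxy)phenyl 2-[(2R,3R)-3,7-bis(benzyloxy)-2-[3,4-bis(benzyloxy)phenyl]-5-methoxy-4-oxochroman-8-yl]acetate F12. A Fries rearrangement catalysed by Sc(OTf)3 (toluene–MeNO2, 50–80 °C) then moves the acyl group to the carbon ortho to the phenolic oxygen.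

**Step 13.** Cleavage of the chelated methyl ether may be incomplete at temperatures the polyphenol tolerates. Benzyl cations may alkylate the phloroglucinol-type rings. The Lewis acid may open ring C or ring F at the benzylic C–O bond, with epimerisation.

Fallback; it sets out from 22 and returns at 23. Hydrogenolysis (H2, Pd(OH)2 on carbon, THF–MeOH, rt) removes the eight benzyl groups under neutral conditions and leaves the aryl ketones, giving (2S,3R)-2-(3,4-dihydroxyphenyl)-3-[(2R,3R)-2-(3,4-dihydroxyphenyl)-3,7-dihydroxy-5-methoxy-4-oxochroman-8-yl]-5,7-dihydroxychroman-4-one F13. The chelated methyl ether alone is then cleaved with BCl3 (CH2Cl2, 0 °C).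

## Further compounds

F1 | step 7 | 1-[4-(allyloxy)-2-hydroxy-6-methoxyphenyl]ethanone | CC(=O)c1c(O)cc(OCC=C)cc1OC
F2 | step 7 | 1-(3-allyl-2,4-dihydroxy-6-methoxyphenyl)ethanone | CC(=O)c1c(O)c(CC=C)c(O)cc1OC
F3 | step 7 | 1-[3-allyl-4-(benzyloxy)-2-hydroxy-6-methoxyphenyl]ethanone | CC(=O)c1c(O)c(CC=C)c(OCc2ccccc2)cc1OC
F4 | step 7 | 1-[3-allyl-4-(benzyloxy)-6-methoxy-2-(methoxymethoxy)phenyl]ethanone | CC(=O)c1c(OCOC)c(CC=C)c(OCc2ccccc2)cc1OC
F5 | step 7 | (E)-1-[3-allyl-4-(benzyloxy)-6-methoxy-2-(methoxymethoxy)phenyl]-3-[3,4-bis(benzyloxy)phenyl]prop-2-en-1-one | O=C(/C=C/c1ccc(OCc2ccccc2)c(OCc2ccccc2)c1)c1c(OCOC)c(CC=C)c(OCc2ccccc2)cc1OC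
F6 | step 7 | [3-allyl-4-(benzyloxy)-6-methoxy-2-(methoxymethoxy)phenyl]{(2R,3S)-3-[3,4-bis(benzyloxy)phenyl]oxiran-2-yl}methanone | O=C([C@@H]1O[C@H]1c1ccc(OCc2ccccc2)c(OCc2ccccc2)c1)c1c(OCOC)c(CC=C)c(OCc2ccccc2)cc1OC
F7 | step 7 | (2R,3R)-8-allyl-7-(benzyloxy)-2-[3,4-bis(benzyloxy)phenyl]-3-hydroxy-5-methoxychroman-4-one | C=CCc1c(OCc3ccccc3)cc(OC)c2c1O[C@H](c1ccc(OCc3ccccc3)c(OCc3ccccc3)c1)[C@@H](O)C2=O
F8 | step 7 | (2R,3R)-8-allyl-3,7-bis(benzyloxy)-2-[3,4-bis(benzyloxy)phenyl]-5-methoxychroman-4-one | C=CCc1c(OCc3ccccc3)cc(OC)c2c1O[C@H](c1ccc(OCc3ccccc3)c(OCc3ccccc3)c1)[C@@H](OCc3ccccc3)C2=O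
F9 | step 7 | 2-[(2R,3R)-3,7-bis(benzyloxy)-2-[3,4-bis(benzyloxy)phenyl]-5-methoxy-4-oxochroman-8-yl]acetaldehyde | O=CCc1c(OCc3ccccc3)cc(OC)c2c1O[C@H](c1ccc(OCc3ccccc3)c(OCc3ccccc3)c1)[C@@H](OCc3ccccc3)C2=O
F10 | step 12 | (2R,3S)-5,7-bis(benzyloxy)-2-[3,4-bis(benzyloxy)phenyl]-3-[(2R,3R)-3,7-bis(benzyloxy)-2-[3,4-bis(benzyloxy)phenyl]-5-methoxy-4-oxochroman-8-yl]chroman-4-one | O=C1c2c(OCc3ccccc3)cc(OCc3ccccc3)cc2O[C@@H](c2ccc(OCc3ccccc3)c(OCc3ccccc3)c2)[C@@H]1c1c(OCc3ccccc3)cc(OC)c2c1O[C@H](c1ccc(OCc3ccccc3)c(OCc3ccccc3)c1)[C@@H](OCc3ccccc3)C2=O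
F11 | step 2 | (2R,3R)-2-[3,4-bis(benzyloxy)phenyl]-4-oxo-3,4-dihydro-2H-pyran-3-yl acetate | C1=CO[C@H](c2ccc(OCc3ccccc3)c(OCc3ccccc3)c2)[C@@H](OC(C)=O)C1=O
F12 | step 10 | 3,5-bis(benzyloxy)phenyl 2-[(2R,3R)-3,7-bis(benzyloxy)-2-[3,4-bis(benzyloxy)phenyl]-5-methoxy-4-oxochroman-8-yl]acetate | O=C(Cc1c(OCc3ccccc3)cc(OC)c2c1O[C@H](c1ccc(OCc3ccccc3)c(OCc3ccccc3)c1)[C@@H](OCc3ccccc3)C2=O)Oc1cc(OCc2ccccc2)cc(OCc2ccccc2)c1
F13 | step 13 | (2S,3R)-2-(3,4-dihydroxyphenyl)-3-[(2R,3R)-2-(3,4-dihydroxyphenyl)-3,7-dihydroxy-5-methoxy-4-oxochroman-8-yl]-5,7-dihydroxychroman-4-one | O=C1c2c(O)cc(O)cc2O[C@H](c2ccc(O)c(O)c2)[C@H]1c1c(O)cc(OC)c2c1O[C@H](c1ccc(O)c(O)c1)[C@@H](O)C2=O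
A1 | alternative 1 | (2R,3S)-3,5,7-tris(benzyloxy)-2-[3,4-bis(benzyloxy)phenyl]-8-[(1Z,3E)-4-methoxy-2-(trimethylsilyloxy)buta-1,3-dien-1-yl]chromane | CO/C=C/C(O[Si](C)(C)C)=C/c1c(OCc3ccccc3)cc(OCc3ccccc3)c2c1O[C@H](c1ccc(OCc3ccccc3)c(OCc3ccccc3)c1)[C@@H](OCc3ccccc3)C2
A2 | alternative 1 | (2S,3R)-2-[3,4-bis(benzyloxy)phenyl]-3-[(2R,3S)-3,5,7-tris(benzyloxy)-2-[3,4-bis(benzyloxy)phenyl]chroman-8-yl]-2,3-dihydro-4H-pyran-4-one | O=C1C=CO[C@H](c2ccc(OCc3ccccc3)c(OCc3ccccc3)c2)[C@H]1c1c(OCc3ccccc3)cc(OCc3ccccc3)c2c1O[C@H](c1ccc(OCc3ccccc3)c(OCc3ccccc3)c1)[C@@H](OCc3ccccc3)C2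
A3 | alternative 2 | (R)-1-[3-allyl-4,6-bis(benzyloxy)-2-hydroxyphenyl]-2-(benzyloxy)-3-(3,4-dihydroxyphenyl)propan-1-one | C=CCc1c(OCc2ccccc2)cc(OCc2ccccc2)c(C(=O)[C@H](OCc2ccccc2)Cc2ccc(O)c(O)c2)c1O
A4 | alternative 2 | (2R,3R)-8-allyl-3,5,7-tris(benzyloxy)-2-(3,4-dihydroxyphenyl)chroman-4-one | C=CCc1c(OCc3ccccc3)cc(OCc3ccccc3)c2c1O[C@H](c1ccc(O)c(O)c1)[C@@H](OCc3ccccc3)C2=O
A5 | alternative 2 | (R)-3-(3,4-dihydroxyphenyl)-2-hydroxypropanoic acid (danshensu) | OC(=O)[C@H](O)Cc1ccc(O)c(O)c1
A6 | alternative 3 | (2R,3R)-3,5,7-tris(benzyloxy)-8-{(E)-3-[2,4-bis(benzyloxy)-6-hydroxyphenyl]-3-oxoprop-1-en-1-yl}-2-[3,4-bis(benzyloxy)phenyl]chroman-4-one | O=C(/C=C/c1c(OCc3ccccc3)cc(OCc3ccccc3)c2c1O[C@H](c1ccc(OCc3ccccc3)c(OCc3ccccc3)c1)[C@@H](OCc3ccccc3)C2=O)c1c(O)cc(OCc2ccccc2)cc1OCc1ccccc1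
A7 | alternative 3 | 5,7-bis(benzyloxy)-3-[(2R,3R)-3,5,7-tris(benzyloxy)-2-[3,4-bis(benzyloxy)phenyl]-4-oxochroman-8-yl]-4H-chromen-4-one | O=c1c2c(OCc3ccccc3)cc(OCc3ccccc3)cc2occ1-c1c(OCc3ccccc3)cc(OCc3ccccc3)c2c1O[C@H](c1ccc(OCc3ccccc3)c(OCc3ccccc3)c1)[C@@H](OCc3ccccc3)C2=O
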